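Robinetinidol-(4β→8)-catechin: upper flavan 2R,3S,4R (2,3-trans, 3,4-cis), joined at C4 to C8 of (2R,3S)-catechin (this carbon is written C8').
Enabling feature: in ring C of the upper flavan (O1, C2, C3, C4, C4a, C8a) the chain O1–C8a–C4a–C4 is a latent ortho-quinone methide of ring A. Its methide carbon C4 carries C8', cis to the C3 oxygen.
Cuts, in retrosynthetic order: ten O–benzyl bonds; O1–C2 (SN2 reclosure at the carbinol level); C3–C4 together with O1–C2 ((4+2) cycloaddition at the ketal level); C4–C8' (aryllithium plus aldehyde); C2–C3 (Grignard reagent plus aldehyde).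
Forward order: rings A and B and the whole catechin unit are bought. C4–C8' is joined first, ring C then closes in the cycloaddition, is opened at its ketal carbon, brought to the CH level and closed again.
Stereochemistry: the two catechin centres come from the chiral pool. C3 and C4 come from endo, suprafacial addition of a (Z)-enol ether to the (E)-methide on the face left open by a chiral phosphoric acid. C2 comes from a Felkin–Anh reduction followed by invertive Mitsunobu closure.

Key step: step 10

Assumption: the sense of induction of the phosphoric acid on this chiral, crowded methide cannot be predicted safely, so (R)-TRIP [(R)-3,3'-bis(2,4,6-triisopropylphenyl)-1,1'-binaphthalene-2,2'-diyl hydrogen phosphate] is written as the matched catalyst and its enantiomer takes its place if the pairing proves mismatched.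

Step 1
Reactants: 1 (+)-catechin
Product: 2 5,7,3',4'-tetra-O-benzylcatechin (2R,3S)
Conditions: BnBr (4.4 equiv), K2CO3, DMF, 0 °C → rt
Reagents that add atoms: benzyl bromide, BrCc1ccccc1
Why: Williamson etherification in which K2CO3 ionises only the four phenols, so the secondary 3-OH stays free and the mild base leaves C2 and C3 of the chiral pool untouched.

Step 2
Reactants: 2 5,7,3',4'-tetra-O-benzylcatechin
Product: 3 3,5,7,3',4'-penta-O-benzylcatechin (2R,3S)
Conditions: NaH, BnBr, DMF, 0 °C → rt
Reagents that add atoms: benzyl bromide, BrCc1ccccc1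
Why: Williamson etherification of the sodium alkoxide; with every phenol already capped no quinone methide of the catechol ring can form, so the strong base should not epimerise C2.

Step 3
Reactants: 3 3,5,7,3',4'-penta-O-benzylcatechin
Product: 4 8-bromo-3,5,7,3',4'-penta-O-benzylcatechin
Conditions: NBS (1.0 equiv), CH2Cl2, −78 → 0 °C
Reagents that add atoms: N-bromosuccinimide, O=C1CCC(=O)N1Br
Why: Electrophilic aromatic bromination goes to the phloroglucinol-type ring, where C8 of 5,7-di-O-benzylated flavan-3-ol ethers is the well-documented site of attack ahead of C6 and of the less activated catechol ring.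

Step 4
Reactants: 5 4-(benzyloxy)-2-hydroxybenzaldehyde
Product: 6 4-(benzyloxy)-2-(tert-butyldimethylsilyloxy)benzaldehyde
Conditions: TBSCl, imidazole, DMF, rt
Reagents that add atoms: tert-butyldimethylsilyl chloride, CC(C)(C)[Si](C)(C)Cl
Why: Imidazole-promoted silyl ether formation masks the acidic phenol, which would quench the aryllithium of step 5, with a group that fluoride removes without acid.

Step 5
Reactants: 4 8-bromo-3,5,7,3',4'-penta-O-benzylcatechin; 6 4-(benzyloxy)-2-(tert-butyldimethylsilyloxy)benzaldehyde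
Product: 8 [4-benzyloxy-2-(tert-butyldimethylsilyloxy)phenyl](penta-O-benzylcatechin-8-yl)methanol (both carbinol epimers), via 8-lithio-penta-O-benzylcatechin 7 (not isolated)
Conditions: n-BuLi, THF, −78 °C; then 6, −78 °C; H2O
Reagents that add atoms: none
Why: Bromine–lithium exchange and 1,2-addition of the aryllithium to an aldehyde, both established for 8-bromo benzylated flavan-3-ols; the carbinol centre forms as an epimer mixture, which does not matter because it becomes the planar methide carbon, and an O-to-O silyl shift in the alkoxide would be harmless because step 6 clears silicon from either oxygen.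

Step 6
Reactants: 8 [4-benzyloxy-2-(tert-butyldimethylsilyloxy)phenyl](penta-O-benzylcatechin-8-yl)methanol
Product: 9 (4-benzyloxy-2-hydroxyphenyl)(penta-O-benzylcatechin-8-yl)methanol (both carbinol epimers)
Conditions: Bu4NF, AcOH (1:1), THF, 0 °C
Reagents that add atoms: none
Why: Fluoride-mediated desilylation under acetic acid buffering frees the phenol close to neutrality, so the easily ionised benzhydrol is not dehydrated before the dienophile is present.

Step 7
Reactants: 10 3,4,5-tris(benzyloxy)benzaldehyde; 11 benzyl chloromethyl ether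
Product: 13 (±)-2-benzyloxy-1-[3,4,5-tris(benzyloxy)phenyl]ethanol, via benzyloxymethylmagnesium chloride 12 (not isolated)
Conditions: Mg, HgCl2 (cat.), THF, −20 °C; then 10, −20 → 0 °C; H2O
Reagents that add atoms: none
Why: Grignard addition in which the alkoxymethyl Grignard reagent is made and used cold, where it does not decompose, and meets a non-enolisable aldehyde; the racemic carbinol centre is removed in step 8.

Step 8
Reactants: 13 (±)-2-benzyloxy-1-[3,4,5-tris(benzyloxy)phenyl]ethanol
Product: 14 2-benzyloxy-1-[3,4,5-tris(benzyloxy)phenyl]ethanone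
Conditions: Dess–Martin periodinane, CH2Cl2, rt
Reagents that add atoms: none
Why: Dess–Martin oxidation of a secondary benzylic alcohol to the aryl ketone under neutral conditions that leave benzyl ethers alone.

Step 9
Reactants: 14 2-benzyloxy-1-[3,4,5-tris(benzyloxy)phenyl]ethanone
Product: 15 (Z)-2-benzyloxy-1-(tert-butyldimethylsilyloxy)-1-[3,4,5-tris(benzyloxy)phenyl]ethene
Conditions: TBSOTf, Et3N, CH2Cl2, 0 °C
Reagents that add atoms: tert-butyldimethylsilyl triflate, CC(C)(C)[Si](C)(C)OS(=O)(=O)C(F)(F)F
Why: Soft enolisation with O-silylation (silyl enol ether formation); the Z isomer with the two oxygens cis is expected because the E isomer would press the benzyloxy group against ring B (allylic 1,3-strain), as is general for aryl alkyl ketones.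

Step 10
Reactants: 9 (4-benzyloxy-2-hydroxyphenyl)(penta-O-benzylcatechin-8-yl)methanol; 15 (Z)-2-benzyloxy-1-(tert-butyldimethylsilyloxy)-1-[3,4,5-tris(benzyloxy)phenyl]ethene
Product: 17 (2S,3S,4R)-3,7-bis(benzyloxy)-2-(tert-butyldimethylsilyloxy)-2-[3,4,5-tris(benzyloxy)phenyl]-4-(penta-O-benzylcatechin-8-yl)chroman (2-OTBS/3-OBn/4-aryl all cis), via (E)-ortho-quinone methide 16 (not isolated)
Conditions: (R)-TRIP (10 mol %), 15 (1.5 equiv), 4 Å MS, toluene, −20 °C → rt
Reagents that add atoms: none
Why: The phosphoric acid ionises the doubly donor-stabilised benzhydrol 9, the sieves take up the water, and the acid stays hydrogen-bonded to O1 of the (E)-methide 16, a 1-oxadiene (O1=C8a–C4a=C4) most electrophilic at C4, so the benzyloxy-bearing carbon of 15, the nucleophilic terminus of the silyl enol ether, bonds to C4 slightly ahead of O1–C2 bond formation in an asynchronous inverse-electron-demand hetero-Diels–Alder reaction. The closest known reaction type is the (4+2) cycloaddition of ortho-quinone methides, released from ortho-hydroxybenzhydrols by Brønsted acids (chiral phosphoric acids included) or by other triggers, with enol ethers, silyl enol ethers, enamides and styrenes to give 2-substituted chromans. Ring C closes as the six-membered cycloadduct from four methide atoms (O1, C8a, C4a, C4) and two alkene atoms (C2, C3), driven by rearomatisation of ring A. C2 and C3 take their cis O/O relation from suprafacial addition to the Z alkene, C4 becomes cis to O3 because both oxygen substituents lie endo under the oxadiene while the catechin ring points outward in the E methide, and the absolute sense (3S,4R) follows from the methide face left open by the chiral phosphate. The step needs regio-, endo and facial selectivity: the siloxy donor on C2 fixes the regiochemistry, the E geometry is secured by the clash a Z methide would suffer between the 2,6-disubstituted catechin ring and O1, the endo preference is the usual one of enol ethers with these oxadienes, and because 9 is a single enantiomer any wrong-face adduct is a diastereomer that chromatography removes. The C2 configuration of 17 has no lasting importance, since step 11 erases it.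

Step 11
Reactants: 17 (2S,3S,4R)-2-silyloxy-3-benzyloxy-4-(catechin-8-yl)flavan ketal
Product: 19 (2S,3R)-2-benzyloxy-3-(4-benzyloxy-2-hydroxyphenyl)-3-(penta-O-benzylcatechin-8-yl)-1-[3,4,5-tris(benzyloxy)phenyl]propan-1-one, via cyclic hemiketal 18 (not isolated)
Conditions: Bu4NF, AcOH (1:1), THF, 0 °C
Reagents that add atoms: none
Why: Fluoride cleaves the Si–O bond of the silyl ketal and the hemiketal opens to the conjugated aryl ketone while the buffer suppresses enolisation at C3 and retro-Michael cleavage; C2 is given up on purpose, because a direct hydride substitution there would have to enter on the ring face screened by the C4 catechin unit and would be expected to favour the unwanted 2,4-cis diaryl isomer.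

Step 12
Reactants: 19 (2S,3R)-keto phenol
Product: 20 (1S,2S,3R)-2-benzyloxy-3-(4-benzyloxy-2-hydroxyphenyl)-3-(penta-O-benzylcatechin-8-yl)-1-[3,4,5-tris(benzyloxy)phenyl]propan-1-ol (1,2-syn)
Conditions: KBH(s-Bu)3 (3 equiv), THF, −78 → −40 °C; H2O
Reagents that add atoms: none
Why: Diastereoselective ketone reduction under polar Felkin–Anh (Cornforth) control: with the non-chelating potassium counter-ion the C–OBn bond turns away from the carbonyl dipole, the bulky diarylmethyl carbon blocks one face and the bulky borohydride enters past the small C–H, which should give the 1,2-syn (1S) carbinol.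

Step 13
Reactants: 20 (1S,2S,3R)-syn alcohol
Product: 21 3,7,3',4',5'-penta-O-benzylrobinetinidol-(4β→8)-3,5,7,3',4'-penta-O-benzylcatechin (upper unit 2R,3S,4R)
Conditions: PPh3, DIAD, THF, 0 °C → rt
Reagents that add atoms: none
Why: Intramolecular Mitsunobu etherification, the known way from syn 1-aryl-3-(2-hydroxyaryl)propane-1,2-diol derivatives to 2,3-trans-flavan-3-ols: the phenol oxygen O1 displaces the activated carbinol oxygen in a 6-exo-tet SN2 process with inversion, turning (1S) into (2R) with ring B trans to O3, and any leakage through the benzylic cation should lead to the same isomer because allylic 1,3-strain holds C3–H in the plane of ring B so that the tethered phenol attacks anti to the benzyloxy group.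

Step 14
Reactants: 21 deca-O-benzyl robinetinidol-(4β→8)-catechin
Product: 22 robinetinidol-(4β→8)-catechin (CNP0261864.3)
Conditions: H2 (1 atm), Pd(OH)2/C, THF–MeOH, rt
Reagents that add atoms: none
Why: Catalytic hydrogenolysis of all ten benzyl ethers, the standard last step of proanthocyanidin syntheses; the cyclic C2–O1 bonds and the C4–C8' bond should persist at one atmosphere and room temperature, and no stereocentre is touched.

Compound list
1 | (+)-catechin (2R,3S) | O[C@H]1Cc2c(O)cc(O)cc2O[C@@H]1c1ccc(O)c(O)c1 | starting material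
2 | 5,7,3',4'-tetra-O-benzylcatechin | c1c(OCc3ccccc3)cc(OCc3ccccc3)c2c1O[C@H](c1ccc(OCc3ccccc3)c(OCc3ccccc3)c1)[C@@H](O)C2 | intermediate
3 | 3,5,7,3',4'-penta-O-benzylcatechin | c1c(OCc3ccccc3)cc(OCc3ccccc3)c2c1O[C@H](c1ccc(OCc3ccccc3)c(OCc3ccccc3)c1)[C@@H](OCc3ccccc3)C2 | intermediate
4 | 8-bromo-3,5,7,3',4'-penta-O-benzylcatechin | Brc1c(OCc3ccccc3)cc(OCc3ccccc3)c2c1O[C@H](c1ccc(OCc3ccccc3)c(OCc3ccccc3)c1)[C@@H](OCc3ccccc3)C2 | intermediate
5 | 4-(benzyloxy)-2-hydroxybenzaldehyde | O=Cc1ccc(OCc2ccccc2)cc1O | starting material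
6 | 4-(benzyloxy)-2-(tert-butyldimethylsilyloxy)benzaldehyde | O=Cc1ccc(OCc2ccccc2)cc1O[Si](C)(C)C(C)(C)C | intermediate
7 | 8-lithio-penta-O-benzylcatechin | [Li]c1c(OCc3ccccc3)cc(OCc3ccccc3)c2c1O[C@H](c1ccc(OCc3ccccc3)c(OCc3ccccc3)c1)[C@@H](OCc3ccccc3)C2 | intermediate
8 | [4-benzyloxy-2-(tert-butyldimethylsilyloxy)phenyl](penta-O-benzylcatechin-8-yl)methanol, carbinol centre as epimer mixture | OC(c1ccc(OCc3ccccc3)cc1O[Si](C)(C)C(C)(C)C)c1c(OCc3ccccc3)cc(OCc3ccccc3)c2c1O[C@H](c1ccc(OCc3ccccc3)c(OCc3ccccc3)c1)[C@@H](OCc3ccccc3)C2 | intermediate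
9 | (4-benzyloxy-2-hydroxyphenyl)(penta-O-benzylcatechin-8-yl)methanol, carbinol centre as epimer mixture | OC(c1ccc(OCc3ccccc3)cc1O)c1c(OCc3ccccc3)cc(OCc3ccccc3)c2c1O[C@H](c1ccc(OCc3ccccc3)c(OCc3ccccc3)c1)[C@@H](OCc3ccccc3)C2 | intermediate
10 | 3,4,5-tris(benzyloxy)benzaldehyde | O=Cc1cc(OCc2ccccc2)c(OCc2ccccc2)c(OCc2ccccc2)c1 | starting material
11 | benzyl chloromethyl ether | ClCOCc1ccccc1 | starting material
12 | benzyloxymethylmagnesium chloride | Cl[Mg]COCc1ccccc1 | intermediate
13 | (±)-2-benzyloxy-1-[3,4,5-tris(benzyloxy)phenyl]ethanol | OC(COCc1ccccc1)c1cc(OCc2ccccc2)c(OCc2ccccc2)c(OCc2ccccc2)c1 | intermediate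
14 | 2-benzyloxy-1-[3,4,5-tris(benzyloxy)phenyl]ethanone | O=C(COCc1ccccc1)c1cc(OCc2ccccc2)c(OCc2ccccc2)c(OCc2ccccc2)c1 | intermediate
15 | (Z)-2-benzyloxy-1-(tert-butyldimethylsilyloxy)-1-[3,4,5-tris(benzyloxy)phenyl]ethene | CC(C)(C)[Si](C)(C)O/C(c1cc(OCc3ccccc3)c(OCc3ccccc3)c(OCc3ccccc3)c1)=C\OCc3ccccc3 | intermediate
16 | (6E)-3-benzyloxy-6-[(penta-O-benzylcatechin-8-yl)methylidene]cyclohexa-2,4-dien-1-one | O=C1C=C(OCc3ccccc3)C=C/C1=C\c1c(OCc3ccccc3)cc(OCc3ccccc3)c2c1O[C@H](c1ccc(OCc3ccccc3)c(OCc3ccccc3)c1)[C@@H](OCc3ccccc3)C2 | intermediate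
17 | (2S,3S,4R)-3,7-bis(benzyloxy)-2-(tert-butyldimethylsilyloxy)-2-[3,4,5-tris(benzyloxy)phenyl]-4-(penta-O-benzylcatechin-8-yl)chroman | c3ccccc3COc1ccc2c(c1)O[C@](O[Si](C)(C)C(C)(C)C)(c1cc(OCc3ccccc3)c(OCc3ccccc3)c(OCc3ccccc3)c1)[C@@H](OCc3ccccc3)[C@H]2c1c(OCc3ccccc3)cc(OCc3ccccc3)c2c1O[C@H](c1ccc(OCc3ccccc3)c(OCc3ccccc3)c1)[C@@H](OCc3ccccc3)C2 | intermediate
18 | 2-hydroxy analogue of 17 (cyclic hemiketal, drawn as first formed) | c3ccccc3COc1ccc2c(c1)O[C@](O)(c1cc(OCc3ccccc3)c(OCc3ccccc3)c(OCc3ccccc3)c1)[C@@H](OCc3ccccc3)[C@H]2c1c(OCc3ccccc3)cc(OCc3ccccc3)c2c1O[C@H](c1ccc(OCc3ccccc3)c(OCc3ccccc3)c1)[C@@H](OCc3ccccc3)C2 | intermediate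
19 | (2S,3R)-2-benzyloxy-3-(4-benzyloxy-2-hydroxyphenyl)-3-(penta-O-benzylcatechin-8-yl)-1-[3,4,5-tris(benzyloxy)phenyl]propan-1-one | O=C(c1cc(OCc3ccccc3)c(OCc3ccccc3)c(OCc3ccccc3)c1)[C@@H](OCc3ccccc3)[C@H](c1ccc(OCc3ccccc3)cc1O)c1c(OCc3ccccc3)cc(OCc3ccccc3)c2c1O[C@H](c1ccc(OCc3ccccc3)c(OCc3ccccc3)c1)[C@@H](OCc3ccccc3)C2 | intermediate
20 | (1S,2S,3R)-2-benzyloxy-3-(4-benzyloxy-2-hydroxyphenyl)-3-(penta-O-benzylcatechin-8-yl)-1-[3,4,5-tris(benzyloxy)phenyl]propan-1-ol (1,2-syn) | O[C@@H](c1cc(OCc3ccccc3)c(OCc3ccccc3)c(OCc3ccccc3)c1)[C@@H](OCc3ccccc3)[C@H](c1ccc(OCc3ccccc3)cc1O)c1c(OCc3ccccc3)cc(OCc3ccccc3)c2c1O[C@H](c1ccc(OCc3ccccc3)c(OCc3ccccc3)c1)[C@@H](OCc3ccccc3)C2 | intermediate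
21 | deca-O-benzyl robinetinidol-(4β→8)-catechin | c3ccccc3COc1ccc2c(c1)O[C@H](c1cc(OCc3ccccc3)c(OCc3ccccc3)c(OCc3ccccc3)c1)[C@@H](OCc3ccccc3)[C@H]2c1c(OCc3ccccc3)cc(OCc3ccccc3)c2c1O[C@H](c1ccc(OCc3ccccc3)c(OCc3ccccc3)c1)[C@@H](OCc3ccccc3)C2 | intermediate
22 | robinetinidol-(4β→8)-catechin (CNP0261864.3) | Oc1ccc2c(c1)O[C@H](c1cc(O)c(O)c(O)c1)[C@@H](O)[C@H]2c1c(O)cc(O)c2c1O[C@H](c1ccc(O)c(O)c1)[C@@H](O)C2 | target

Total step count: 14. Longest linear sequence: 10 steps (1, 2, 3, 5, 6, 10, 11, 12, 13, 14).

Steps most likely to fail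

Step 10.
- **Risk:** weak endo/exo or facial discrimination at the crowded, strongly stabilised methide, slow addition, and protodesilylation of the enol ether by the acid and the released water.
- **Fallback (sets out from 9 and 14, comes back at 19):** the cycloaddition is replaced by a base-triggered conjugate addition. Benzhydrol 9 is condensed with p-toluenesulfinic acid (CH2Cl2, rt) to the sulfone 5-benzyloxy-2-[(penta-O-benzylcatechin-8-yl)(tosyl)methyl]phenol F1. Ketone 14 is deprotonated with LiN(SiMe3)2 (THF, −78 °C) to its chelated lithium (Z)-enolate F2. An excess of the enolate expels sulfinate from the sulfone, which regenerates methide 16 in a medium free of water and acid. The enolate then adds to C4 in a Michael reaction organised by a lithium bridge between the enolate and methide oxygens. Protonation gives keto phenol 19 directly, so 17 and step 11 are bypassed.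

Step 12.
- **Risk:** competition from a chelated or purely sterically governed transition state and hence low syn selectivity, slow reduction of a substrate that rests largely in its ring form, or enolisation at C3.
- **Fallback (sets out from 19, comes back at 21):** the carbinol configuration is made irrelevant by a stereoconvergent closure. Ketone 19 is reduced without regard to selectivity (NaBH4, THF–MeOH, 0 °C), which gives 20 together with its C1 epimer, the (1R,2S,3R)-anti alcohol F3. The mixture is treated with catalytic p-toluenesulfonic acid and 4 Å MS in CH2Cl2 at 0 °C. Both epimers ionise to the same benzylic cation stabilised by ring B, F4, which the tethered phenol captures. Allylic 1,3-strain holds C3–H in the plane of ring B, so O1 should enter anti to the benzyloxy group and give the 2,3-trans product 21. This follows the acid-catalysed cyclisation of 1-aryl-3-(2-hydroxyaryl)propane-1,2-diols to mainly trans-flavan-3-ols.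

Step 13.
- **Risk:** sluggish activation of the crowded carbinol, ionisation with loss of stereospecificity, or elimination towards an enol ether.

Further compounds
F1 | step 10 | 5-benzyloxy-2-[(penta-O-benzylcatechin-8-yl)(tosyl)methyl]phenol, sulfonyl carbon as epimer mixture | Cc1ccc(cc1)S(=O)(=O)C(c1ccc(OCc3ccccc3)cc1O)c1c(OCc3ccccc3)cc(OCc3ccccc3)c2c1O[C@H](c1ccc(OCc3ccccc3)c(OCc3ccccc3)c1)[C@@H](OCc3ccccc3)C2
F2 | step 10 | lithium (Z)-enolate of 14 | [Li]O/C(c1cc(OCc3ccccc3)c(OCc3ccccc3)c(OCc3ccccc3)c1)=C\OCc3ccccc3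
F3 | step 12 | (1R,2S,3R)-anti alcohol, C1 epimer of 20 | O[C@H](c1cc(OCc3ccccc3)c(OCc3ccccc3)c(OCc3ccccc3)c1)[C@@H](OCc3ccccc3)[C@H](c1ccc(OCc3ccccc3)cc1O)c1c(OCc3ccccc3)cc(OCc3ccccc3)c2c1O[C@H](c1ccc(OCc3ccccc3)c(OCc3ccccc3)c1)[C@@H](OCc3ccccc3)C2
F4 | step 12 | benzylic cation from 20 and F3 | [CH+](c1cc(OCc3ccccc3)c(OCc3ccccc3)c(OCc3ccccc3)c1)[C@@H](OCc3ccccc3)[C@H](c1ccc(OCc3ccccc3)cc1O)c1c(OCc3ccccc3)cc(OCc3ccccc3)c2c1O[C@H](c1ccc(OCc3ccccc3)c(OCc3ccccc3)c1)[C@@H](OCc3ccccc3)C2
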